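**Strategy.** Ring A of dielsianone carries its C5 hydroxyl next to the acyl-bearing C6 (carbonyl carbon Ca). Once ring B is cut away, the oxygens on C8 and C8a become mirror images across the C5–C6 bond. That edge is therefore built from a symmetric aryne. 4,5-Bis(benzyloxy)benzyne, unmasked with CsF from its 2-(trimethylsilyl)aryl triflate, takes up 4-methoxyphenylacetic acid by O-attack followed by acyl shift. This forms C5–O and C6–Ca in one operation without any regiochemical question. The chelated C5 hydroxyl then guides the endgame: methylene oxidation to the diketone, debenzylation, prenal annulation of ring B at C4a and O1, and methylation of the C8 hydroxyl.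

Key step: step 4

Remark on numbering: chromene numbering (O1, C2, C3, C4, C4a, C5 to C8, C8a) is used for the atoms of rings A and B at every stage. Ca is the carbonyl carbon on C6, Cb is the carbonyl carbon on the anisyl ring (ring C). The target has no stereocentre.

Remark on design: benzyl ethers are kept on the aryne rather than methyl ethers. The two ring A oxygens can then be freed later without touching the ring C methoxy group, which is also para to a carbonyl.

**Step 1**
Reactants: 1 3,4-bis(benzyloxy)benzaldehyde
Product: 3 3,4-bis(benzyloxy)phenol, via 3,4-bis(benzyloxy)phenyl formate 2 (not isolated)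
Conditions: mCPBA (1.3 equiv), CH2Cl2, 0 °C to rt; aq. NaHCO3 wash; then K2CO3 (cat.), MeOH, rt
Reagents that add atoms: mCPBA (3-chloroperoxybenzoic acid), O=C(OO)c1cccc(Cl)c1
Why: Baeyer–Villiger (Dakin-type) oxidation, in which the electron-rich aryl group of the benzaldehyde migrates to oxygen in preference to hydride and the labile formate 2 is cleaved by base-catalysed methanolysis without touching the benzyl ethers.

**Step 2**
Reactants: 3 3,4-bis(benzyloxy)phenol
Product: 4 2-bromo-4,5-bis(benzyloxy)phenol
Conditions: NBS (1.0 equiv), MeCN, −10 to 0 °C, dark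
Reagents that add atoms: NBS (N-bromosuccinimide), O=C1CCC(=O)N1Br
Why: Electrophilic aromatic bromination, in which the free hydroxyl directs ortho and the site para to the neighbouring benzyloxy group is the open one (the other ortho site is squeezed between two oxygens), while a polar solvent in the dark suppresses radical attack on the benzylic CH2 groups.

**Step 3**
Reactants: 4 2-bromo-4,5-bis(benzyloxy)phenol
Product: 7 4,5-bis(benzyloxy)-2-(trimethylsilyl)phenyl trifluoromethanesulfonate, via aryl trimethylsilyl ether 5 (not isolated), via lithium 2-silylphenoxide 6 (not isolated)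
Conditions: HMDS, THF, 70 °C, then evaporate under vacuum; n-BuLi (1.1 equiv), THF, −78 °C; Tf2O (1.2 equiv), −78 °C to rt
Reagents that add atoms: HMDS (hexamethyldisilazane), C[Si](C)(C)N[Si](C)(C)C; Tf2O (trifluoromethanesulfonic anhydride), O=S(=O)(OS(=O)(=O)C(F)(F)F)C(F)(F)F
Why: Standard 2-silylaryl triflate sequence of O-silylation, bromine–lithium exchange (faster than benzylic deprotonation at −78 °C), retro-Brook 1,3 O-to-C silyl shift to phenoxide 6 and O-triflation.

**Step 4**
Reactants: 7 4,5-bis(benzyloxy)-2-(trimethylsilyl)phenyl trifluoromethanesulfonate; 8 4-methoxyphenylacetic acid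
Product: 12 1-[4,5-bis(benzyloxy)-2-hydroxyphenyl]-2-(4-methoxyphenyl)ethan-1-one, via 4,5-bis(benzyloxy)benzyne 9 (not isolated), via ortho-caesiated aryl ester 10 (not isolated), via benzoxetene alkoxide 11 (not isolated)
Conditions: 7 (1.5 equiv), 8 (1.0 equiv), CsF (4 equiv), THF (0.02 M), 125 °C, sealed tube, Ar; aq. NH4Cl work-up
Reagents that add atoms: none
Why: Fluoride strips the silyl group of 7 and triflate leaves, giving the C2v-symmetric aryne 9, to which the carboxylate oxygen of 8 adds to give the ortho-metallated aryl ester 10. The carbanion attacks its own ester carbonyl (4-exo-trig) to form the strained alkoxide 11, which opens by C–O cleavage to the chelated phenoxide of 12, so the aryne has formally inserted into the acid C–O bond and both C5–O and C6–Ca are made. This is the known CsF-mediated insertion of arynes from 2-silylaryl triflates into carboxylic acids, an intermolecular relative of the anionic ortho-Fries acyl shift. The four-membered ring is only transient, so no ring and no stereocentre remain in 12. Regioselectivity does not arise because the two aryne carbons of 9 are equivalent, each para to one benzyloxy group and meta to the other. The chemoselectivity needed, acyl shift rather than protonation to the plain aryl ester, is served by heat, high dilution and the aprotic medium, and the CH2 oxidation level of 8 leaves the ester carbonyl as the only electrophile within reach of the carbanion.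

**Step 5**
Reactants: 12 1-[4,5-bis(benzyloxy)-2-hydroxyphenyl]-2-(4-methoxyphenyl)ethan-1-one
Product: 13 1-[4,5-bis(benzyloxy)-2-hydroxyphenyl]-2-(4-methoxyphenyl)ethane-1,2-dione
Conditions: SeO2 (1.5 equiv), 1,4-dioxane–H2O (20:1), 100 °C
Reagents that add atoms: selenium dioxide, O=[Se]=O
Why: Riley oxidation, in which the CH2 between Ca and the anisyl ring enolises readily and is the only activated methylene, while the C5 hydroxyl is tamed by its hydrogen bond to Ca=O.

**Step 6**
Reactants: 13 1-[4,5-bis(benzyloxy)-2-hydroxyphenyl]-2-(4-methoxyphenyl)ethane-1,2-dione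
Product: 14 1-(4-methoxyphenyl)-2-(2,4,5-trihydroxyphenyl)ethane-1,2-dione
Conditions: BCl3 (5 equiv), pentamethylbenzene (6 equiv), CH2Cl2, −78 to −40 °C; then H2O; handled under Ar and used directly
Reagents that add atoms: none
Why: Lewis-acid debenzylation with a cation scavenger, in which BCl3 ionises the aryl benzyl ethers at low temperature, pentamethylbenzene traps the benzyl cation by Friedel–Crafts alkylation so that ring A is not C-benzylated, and both the unchelated ring C methyl ether and the reducible diketone (which rules out hydrogenolysis) are spared.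

**Step 7**
Reactants: 14 1-(4-methoxyphenyl)-2-(2,4,5-trihydroxyphenyl)ethane-1,2-dione; 15 3-methylbut-2-enal
Product: 17 1-(5,8-dihydroxy-2,2-dimethyl-2H-chromen-6-yl)-2-(4-methoxyphenyl)ethane-1,2-dione, via ortho-quinone methide 16 (not isolated)
Conditions: 15 (3 equiv), pyridine, 120 °C, sealed tube, Ar
Reagents that add atoms: none
Why: Base-mediated formal [3+3] chromene annulation, in which C4a (the only ring carbon flanked by two oxygens) adds to the aldehyde, loss of water gives 16, and oxa-6π electrocyclisation closes ring B on the C8a oxygen because the C5 hydroxyl is held by Ca=O; pyridine is preferred to a diamine catalyst, which would condense with the diketone.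

**Step 8**
Reactants: 17 1-(5,8-dihydroxy-2,2-dimethyl-2H-chromen-6-yl)-2-(4-methoxyphenyl)ethane-1,2-dione
Product: 18 dielsianone, 1-(5-hydroxy-8-methoxy-2,2-dimethyl-2H-chromen-6-yl)-2-(4-methoxyphenyl)ethane-1,2-dione
Conditions: MeI (1.1 equiv), K2CO3 (1.1 equiv), DMF, 0 °C to rt
Reagents that add atoms: iodomethane, CI
Why: Williamson ether synthesis under weak base, in which only the C8 hydroxyl is available because the C5 hydroxyl is hydrogen-bonded to Ca=O and flanked by C4 and the acyl group, with DMF chosen over acetone to exclude aldol chemistry at the diketone.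

**Compound list**
1 | 3,4-bis(benzyloxy)benzaldehyde | O=Cc1ccc(OCc2ccccc2)c(OCc2ccccc2)c1 | starting material
2 | 3,4-bis(benzyloxy)phenyl formate | O=COc1ccc(OCc2ccccc2)c(OCc2ccccc2)c1 | intermediate (not isolated)
3 | 3,4-bis(benzyloxy)phenol | Oc1ccc(OCc2ccccc2)c(OCc2ccccc2)c1 | intermediate
4 | 2-bromo-4,5-bis(benzyloxy)phenol | Oc1cc(OCc2ccccc2)c(OCc2ccccc2)cc1Br | intermediate
5 | [2-bromo-4,5-bis(benzyloxy)phenoxy]trimethylsilane | C[Si](C)(C)Oc1cc(OCc2ccccc2)c(OCc2ccccc2)cc1Br | intermediate (not isolated)
6 | lithium 4,5-bis(benzyloxy)-2-(trimethylsilyl)phenoxide | [Li+].[O-]c1cc(OCc2ccccc2)c(OCc2ccccc2)cc1[Si](C)(C)C | intermediate (not isolated)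
7 | 4,5-bis(benzyloxy)-2-(trimethylsilyl)phenyl trifluoromethanesulfonate | C[Si](C)(C)c1cc(OCc2ccccc2)c(OCc2ccccc2)cc1OS(=O)(=O)C(F)(F)F | intermediate
8 | 4-methoxyphenylacetic acid | COc1ccc(CC(=O)O)cc1 | starting material
9 | 4,5-bis(benzyloxy)benzyne | C1#CC=C(OCc2ccccc2)C(OCc2ccccc2)=C1 | intermediate (not isolated)
10 | [4,5-bis(benzyloxy)-2-{[(4-methoxyphenyl)acetyl]oxy}phenyl]caesium | [Cs+].COc1ccc(CC(=O)Oc2cc(OCc3ccccc3)c(OCc3ccccc3)c[c-]2)cc1 | intermediate (not isolated)
11 | caesium 4,5-bis(benzyloxy)-2-(4-methoxybenzyl)-2H-benzo[b]oxet-2-olate (racemic, transient) | [Cs+].COc1ccc(CC2([O-])Oc3cc(OCc4ccccc4)c(OCc4ccccc4)cc32)cc1 | intermediate (not isolated)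
12 | 1-[4,5-bis(benzyloxy)-2-hydroxyphenyl]-2-(4-methoxyphenyl)ethan-1-one | COc1ccc(CC(=O)c2cc(OCc3ccccc3)c(OCc3ccccc3)cc2O)cc1 | intermediate
13 | 1-[4,5-bis(benzyloxy)-2-hydroxyphenyl]-2-(4-methoxyphenyl)ethane-1,2-dione | COc1ccc(C(=O)C(=O)c2cc(OCc3ccccc3)c(OCc3ccccc3)cc2O)cc1 | intermediate
14 | 1-(4-methoxyphenyl)-2-(2,4,5-trihydroxyphenyl)ethane-1,2-dione | COc1ccc(C(=O)C(=O)c2cc(O)c(O)cc2O)cc1 | intermediate
15 | 3-methylbut-2-enal (prenal) | CC(C)=CC=O | starting material
16 | 1-[2,5-dihydroxy-3-(3-methylbut-2-en-1-ylidene)-4-oxocyclohexa-1,5-dien-1-yl]-2-(4-methoxyphenyl)ethane-1,2-dione (C8a=O, exocyclic C4a=C4; geometry not defined) | COc1ccc(C(=O)C(=O)C2=C(O)C(=CC=C(C)C)C(=O)C(O)=C2)cc1 | intermediate (not isolated)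
17 | 1-(5,8-dihydroxy-2,2-dimethyl-2H-chromen-6-yl)-2-(4-methoxyphenyl)ethane-1,2-dione | COc1ccc(C(=O)C(=O)c2cc(O)c3c(c2O)C=CC(C)(C)O3)cc1 | intermediate
18 | dielsianone, 1-(5-hydroxy-8-methoxy-2,2-dimethyl-2H-chromen-6-yl)-2-(4-methoxyphenyl)ethane-1,2-dione | COc1ccc(C(=O)C(=O)c2cc(OC)c3c(c2O)C=CC(C)(C)O3)cc1 | target

**Total step count:** 8. **Longest linear sequence:** 8 steps (1 to 18); 8 and 15 are purchased.

**Steps most likely to fail**

1. **Step 4.**
 - What may go wrong: the ortho carbanion may be protonated, by the acid proton or by the acidic CH2 of the ester, before it reaches the carbonyl. The reaction would then stop at plain O-arylation. The phenoxide or enolate of the product may also capture a second aryne.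
 - Fallback: it sets out from 8 and returns at 12, using acid-mediated instead of anionic C-acylation. Commercial benzene-1,2,4-triol is acylated with 8 in BF3·OEt2 at 80–90 °C. This is the Friedel–Crafts/Nencki acylation used for isoflavone deoxybenzoins, with attack at the carbon ortho to one hydroxyl and para to another. It should give 2-(4-methoxyphenyl)-1-(2,4,5-trihydroxyphenyl)ethan-1-one F1. BnBr (2.1 equiv), K2CO3, DMF, rt should then benzylate the two unchelated hydroxyls and give 12.

2. **Step 7.**
 - What may go wrong: the hydroxyhydroquinone ring may be oxidised by air in hot base, prenal may self-condense faster than C4a attacks it, or part of the closure may go to the wrong oxygen.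
 - Fallback: it sets out from 14 and returns at 17, and forms the O1–C2 bond first. 3-Chloro-3-methylbut-1-yne, K2CO3 (1 equiv), KI, DMF, 60 °C under Ar should alkylate the most acidic hydroxyl (on C8a, para to Ca). This should give 1-{2,5-dihydroxy-4-[(2-methylbut-3-yn-2-yl)oxy]phenyl}-2-(4-methoxyphenyl)ethane-1,2-dione F2. Heating in N,N-diethylaniline or xylene (140–180 °C) should then trigger the aromatic propargyl Claisen rearrangement to C4a, since the other ortho carbon C8 is blocked. A 1,5-hydrogen shift and oxa-6π closure follow and give 17.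

3. **Step 5.**
 - What may go wrong: attack of SeO2 on the enol may be sluggish, the electron-rich ring A may be over-oxidised, selenium may be incorporated, or ring–chain tautomerism of the 2-hydroxybenzil to its cyclic hemiketal may complicate isolation.
 - Fallback: it sets out from 12 and returns at 13, in two separate oxidation levels. KN(SiMe3)2 (2.2 equiv), THF, −78 °C, then 3-phenyl-2-(phenylsulfonyl)oxaziridine (Davis hydroxylation of the phenoxide–enolate dianion) should give racemic 1-[4,5-bis(benzyloxy)-2-hydroxyphenyl]-2-hydroxy-2-(4-methoxyphenyl)ethan-1-one F3. MnO2, CH2Cl2, rt should then oxidise this benzoin to 13.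

**Further compounds**
F1 | step 4 | 2-(4-methoxyphenyl)-1-(2,4,5-trihydroxyphenyl)ethan-1-one | COc1ccc(CC(=O)c2cc(O)c(O)cc2O)cc1
F2 | step 7 | 1-{2,5-dihydroxy-4-[(2-methylbut-3-yn-2-yl)oxy]phenyl}-2-(4-methoxyphenyl)ethane-1,2-dione | COc1ccc(C(=O)C(=O)c2cc(O)c(OC(C)(C)C#C)cc2O)cc1
F3 | step 5 | 1-[4,5-bis(benzyloxy)-2-hydroxyphenyl]-2-hydroxy-2-(4-methoxyphenyl)ethan-1-one (racemic) | COc1ccc(C(O)C(=O)c2cc(OCc3ccccc3)c(OCc3ccccc3)cc2O)cc1
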